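**Plan**

1. Working numbers: ring A = C1(Me)=C2–C3–C8–C9–C10, ring B = C3–C4–C5(Me)–C6(=O)–C7(Me)–C8, exocyclic C10=C11–C12(OH)–C13, side chain C9–C1′=C2′(Me)–C3′/C4′(Me) oxirane–C5′=C6′–C7′O2H.
2. Enabling feature: C6 (ring-B ketone) and C10 (ring-A alkylidene carbon) are 1,7-related through the C1=C2 olefin (C10–C1=C2–C3–C4–C5–C6). With C10 as a ketone, C3 is the γ-carbon of an enone and C4 the β-carbon of a C6 enone, so the C3–C4 bond of ring B is the retron of an intramolecular vinylogous Michael addition.
3. Cuts: C3–C4 (ring B, key step); C10=C11 (alkynylation and Meyer–Schuster rearrangement at the C10 ketone); C1′=C2′, C3′=C4′ (before epoxidation) and C5′=C6′ (three Wittig olefinations); C9–C1′ (enolate hydroxymethylation); C5–C6 (Grignard addition to an aldehyde made from the isopropenyl group).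
4. Forward order: ring A is (R)-carvone, which brings C1, C2, C3, C8, C9, C10, the C1 methyl and C6/C7/C7-methyl. Ring B is the last ring of the carbon framework to be closed (step 7), with its enolate stored as a silyl enol ether so that only the C10 ketone is homologated. The side chain is then grown and the oxirane placed on it.
5. Stereochemistry: C8 from (R)-carvone; C9 by trans-selective enolate aldol; C3 by the tether (cis fusion); C5 and C7 by equilibration; C12 by CBS reduction; C3′/C4′ by Sharpless epoxidation; olefin geometries from stabilised ylides and the thermodynamic preference of the Meyer–Schuster enone.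

Key step: step 7

Remark: compounds 6 to 16 are carried as mixtures at C7 (7 also at C6, 12 at C10, 16 at C5); these centres are either destroyed or equilibrated in step 12, so the mixture is taken as inconsequential.

**Route**

Step 1
Reactants: 1 (R)-(−)-carvone
Product: 3 trans-6-(hydroxymethyl)carvone, via lithium enolate 2 (not isolated)
Conditions: LiN(iPr)2, THF, −78 °C; CH2O (gas, from cracked paraformaldehyde), −78 °C; H2O
Reagents that add atoms: formaldehyde, C=O
Why: Kinetic α′-deprotonation gives the cross-conjugated lithium enolate, whose aldol addition to formaldehyde should occur anti to the C8 isopropenyl group, so C9 is set trans to C8 by substrate control (the diequatorial product is also the thermodynamic one).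

Step 2
Reactants: 3 trans-6-(hydroxymethyl)carvone
Product: 4 TBS ether of 3
Conditions: TBSCl, imidazole, DMF, 0 °C to rt
Reagents that add atoms: tert-butyldimethylsilyl chloride, CC(C)(C)[Si](C)(C)Cl
Why: Silyl ether protection of the primary alcohol prevents it from opening the epoxide of step 3 and touches no stereocentre.

Step 3
Reactants: 4 TBS ether of 3
Product: 5 isopropenyl epoxide
Conditions: mCPBA, NaHCO3, CH2Cl2, 0 °C
Reagents that add atoms: 3-chloroperoxybenzoic acid, OOC(=O)c1cccc(Cl)c1
Why: Prilezhaev epoxidation should select the electron-rich 1,1-disubstituted olefin over the enone, and the new epoxide centre (a mixture) is erased in step 4.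

Step 4
Reactants: 5 isopropenyl epoxide
Product: 6 aldehyde
Conditions: InCl3 (10 mol %), THF, rt
Reagents that add atoms: none
Why: Meinwald rearrangement, in which Lewis-acid opening to the tertiary cation at C7 and a 1,2-hydride shift give the C6 aldehyde, with C7 formed as an epimer mixture that is corrected in step 12.

Step 5
Reactants: 6 aldehyde
Product: 7 allylic alcohol
Conditions: CH2=C(CH3)MgBr, THF, −78 °C; H2O
Reagents that add atoms: isopropenylmagnesium bromide, CC(=C)[Mg]Br
Why: Grignard addition should be chemoselective because the aldehyde is far more electrophilic than the hindered conjugated C10 ketone at −78 °C, and the carbinol configuration is irrelevant since C6 is oxidised next.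

Step 6
Reactants: 7 allylic alcohol
Product: 8 enone-tethered carvone
Conditions: Dess–Martin periodinane, NaHCO3, CH2Cl2, 0 °C to rt
Reagents that add atoms: none
Why: Dess–Martin oxidation of the secondary allylic alcohol gives the isopropenyl ketone (the Michael acceptor) under non-basic conditions that spare the β-silyloxy ketone.

Step 7
Reactants: 8 enone-tethered carvone
Product: 11 cis-fused bicyclic enone carrying the ring-B TBS enol ether, via linear lithium dienolate 9 (not isolated), via ring-B enolate 10 (not isolated)
Conditions: Al(OC6H3Ph2-2,6)3 (2.2 equiv, preformed), PhMe, −78 °C; lithium 2,2,6,6-tetramethylpiperidide (1.2 equiv), THF, −78 °C; TBSOTf (1.5 equiv), −78 to −40 °C; aq. NaHCO3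
Reagents that add atoms: tert-butyldimethylsilyl trifluoromethanesulfonate, CC(C)(C)[Si](C)(C)OS(=O)(=O)C(F)(F)F
Why: Proposed new method: the bulky aluminium phenoxide is expected to bind both carbonyl oxygens and bury the flanking C9–H and C7–H, so the lithium amide can only remove a γ-hydrogen at C3 to give linear dienolate 9, whose C3 terminus adds to C4 of the aluminium-activated isopropenyl ketone (intramolecular vinylogous Michael addition) before enolate 10 is silylated on oxygen. The closest known reaction types are the γ-selective deprotonation and vinylogous aldol addition of conjugated carbonyl compounds held in the same aluminium phenoxide pocket, and the base-mediated intramolecular vinylogous Michael addition of cyclohexenone dienolates; their combination on a tethered enone acceptor has not been shown. Ring B closes by 6-endo-trig attack of C3 on the terminal carbon of the enone. The one new stereocentre, C3, is controlled by C8, because bond formation must follow the dienolate π axis at C3 and the three-atom tether (C7–C6–C5) reaches C3 only on the face syn to the C8–C7 bond, which enforces the cis ring fusion. The step needs γ (C3) attack instead of α′ (C9) or α (C1) attack and kinetic control at C3; the substrate secures this because C9 is tertiary and shielded by its silyloxymethyl group, attack through C1 would require a bridged eight-membered ring, and the cyclised enolate is captured at low temperature before the γ-centre can equilibrate. The resulting silyl enol ether also distinguishes the C6 ketone from the C10 ketone for steps 8 to 10.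

Step 8
Reactants: 11 cis-fused bicyclic enone carrying the ring-B TBS enol ether
Product: 12 tertiary propargylic alcohol
Conditions: CH3C≡CLi, THF, −78 to 0 °C; H2O
Reagents that add atoms: 1-propynyllithium, [Li]C#CC
Why: 1,2-Addition of a weakly basic alkynyllithium to the only free carbonyl (C10) should proceed because C6 is masked as its silyl enol ether, and the C10 configuration is irrelevant since C10 becomes trigonal in step 9.

Step 9
Reactants: 12 tertiary propargylic alcohol
Product: 13 (E)-dienone
Conditions: Ph3PAuNTf2 (2 mol %), MeOH (1 equiv), PhMe, rt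
Reagents that add atoms: none
Why: Meyer–Schuster rearrangement (formal 1,3-hydroxyl shift and tautomerisation) gives the C10=C11–C12(=O) enone, and the E geometry (acetyl syn to C9) should prevail because the Z isomer would press the acetyl group against the C1 methyl group.

Step 10
Reactants: 13 (E)-dienone
Product: 14 (12R)-allylic alcohol
Conditions: (S)-2-methyl-CBS-oxazaborolidine (20 mol %), catecholborane, PhMe, −78 °C
Reagents that add atoms: none
Why: CBS reduction with the alkenyl residue as the large and methyl as the small group should give the (R)-carbinol at C12 under reagent control, while catecholborane at low temperature leaves the silyl enol ether and the diene alone.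

Step 11
Reactants: 14 (12R)-allylic alcohol
Product: 15 (12R)-acetate
Conditions: Ac2O, pyridine, DMAP (cat.), CH2Cl2, 0 °C
Reagents that add atoms: acetic anhydride, CC(=O)OC(C)=O
Why: Acylation protects C12–OH so that it neither competes in the Sharpless epoxidation of step 16 nor is oxidised in steps 13 and 17.

Step 12
Reactants: 15 (12R)-acetate
Product: 17 keto alcohol having both ring-B methyl groups equatorial, via keto alcohol epimer mixture 16 (not isolated)
Conditions: HF·pyridine, pyridine, THF, 0 °C to rt; then DBU (0.5 equiv), PhMe, 40 °C
Reagents that add atoms: none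
Why: Fluoride desilylation removes the primary silyl ether and the silyl enol ether, and base-mediated epimerisation should then place the C5 and C7 methyl groups equatorial on the ring-B chair, whose conformation is fixed by allylic strain between C12 and the C9 substituent (thermodynamic control of C5 and C7).

Step 13
Reactants: 17 keto alcohol having both ring-B methyl groups equatorial
Product: 19 (E)-enal, via keto aldehyde 18 (not isolated)
Conditions: Dess–Martin periodinane, NaHCO3, CH2Cl2, 0 °C; filtration, solvent switch; Ph3P=C(CH3)CHO, PhMe, 70 °C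
Reagents that add atoms: 2-(triphenylphosphoranylidene)propanal, CC(C=O)=P(c1ccccc1)(c1ccccc1)c1ccccc1
Why: Dess–Martin oxidation followed by Wittig olefination with a stabilised ylide should give the E-trisubstituted C1′=C2′ olefin and react only at the aldehyde, not at the hindered C6 ketone.

Step 14
Reactants: 19 (E)-enal
Product: 20 (E,E)-dienal
Conditions: Ph3P=C(CH3)CHO, PhMe, 90 °C
Reagents that add atoms: 2-(triphenylphosphoranylidene)propanal, CC(C=O)=P(c1ccccc1)(c1ccccc1)c1ccccc1
Why: A second Wittig olefination with the same stabilised ylide should install the E-configured C3′=C4′ olefin with its methyl group.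

Step 15
Reactants: 20 (E,E)-dienal
Product: 21 (E,E)-dienol
Conditions: NaBH4, MeOH/THF, −40 °C
Reagents that add atoms: none
Why: Borohydride 1,2-reduction should be chemoselective for the aldehyde over the doubly α-branched C6 ketone and the acetate, which avoids any hydride reagent that would attack the ketone.

Step 16
Reactants: 21 (E,E)-dienol
Product: 22 epoxy alcohol
Conditions: Ti(OiPr)4 (10 mol %), L-(+)-diisopropyl tartrate (12 mol %), t-BuOOH, 4 Å MS, CH2Cl2, −20 °C
Reagents that add atoms: tert-butyl hydroperoxide, CC(C)(C)OO
Why: Sharpless asymmetric epoxidation touches only the olefin allylic to the free hydroxyl, and L-(+)-tartrate should deliver oxygen to the face that gives the (2S,3S)-type epoxy alcohol of an (E)-allylic alcohol, setting C3′ and C4′ by reagent control.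

Step 17
Reactants: 22 epoxy alcohol
Product: 24 methyl ester and C12 acetate of the target, via epoxy aldehyde 23 (not isolated)
Conditions: Dess–Martin periodinane, NaHCO3, CH2Cl2, 0 °C; then Ph3P=CHCO2Me, rt
Reagents that add atoms: methyl (triphenylphosphoranylidene)acetate, COC(=O)C=P(c1ccccc1)(c1ccccc1)c1ccccc1
Why: Buffered Dess–Martin oxidation gives an epoxy aldehyde with no α-hydrogen, and in-flask Wittig olefination with the stabilised ylide should give the E-enoate without opening the vinyl oxirane.

Step 18
Reactants: 24 methyl ester and C12 acetate of the target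
Product: 25 CNP0414188.1
Conditions: LiOH, THF/MeOH/H2O, 0 °C to rt; cold 1 M HCl to pH 5
Reagents that add atoms: lithium hydroxide, [Li+].[OH-]
Why: Saponification cleaves the methyl ester and the acetate together, and the only base-labile centres (C5, C7) already hold their thermodynamic configuration.

**Compound list**

1 | (R)-(−)-carvone | CC1=CC[C@@H](C(C)=C)CC1=O | starting material
2 | cross-conjugated lithium enolate of carvone (C9=C10–OLi) | CC1=CC[C@@H](C(C)=C)C=C1[O-].[Li+] | intermediate
3 | trans-6-(hydroxymethyl)carvone (CH2OH on C9, trans to the isopropenyl group on C8) | CC1=CC[C@@H](C(C)=C)[C@H](CO)C1=O | intermediate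
4 | TBS ether of 3 | CC1=CC[C@@H](C(C)=C)[C@H](CO[Si](C)(C)C(C)(C)C)C1=O | intermediate
5 | isopropenyl epoxide of 4 (2-methyloxiran-2-yl on C8, both epimers) | CC1=CC[C@@H](C2(C)CO2)[C@H](CO[Si](C)(C)C(C)(C)C)C1=O | intermediate
6 | aldehyde, C8 bearing CH(CH3)CHO (C7 epimers) | CC1=CC[C@@H](C(C)C=O)[C@H](CO[Si](C)(C)C(C)(C)C)C1=O | intermediate
7 | allylic alcohol, C8 bearing CH(CH3)CH(OH)C(CH3)=CH2 (mixture at C6 and C7) | CC1=CC[C@@H](C(C)C(O)C(C)=C)[C@H](CO[Si](C)(C)C(C)(C)C)C1=O | intermediate
8 | enone-tethered carvone, C8 bearing CH(CH3)C(=O)C(CH3)=CH2 (C7 epimers) | CC1=CC[C@@H](C(C)C(=O)C(C)=C)[C@H](CO[Si](C)(C)C(C)(C)C)C1=O | intermediate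
9 | linear lithium dienolate of 8 (LiO–C10=C1–C2=C3, aluminium-bound; drawn as the lithium salt) | CC=1C=C[C@@H](C(C)C(=O)C(C)=C)[C@H](CO[Si](C)(C)C(C)(C)C)C=1[O-].[Li+] | intermediate
10 | cyclised ring-B enolate (C5=C6–O−, aluminium-bound; drawn as the lithium salt) | CC1=C[C@H]2CC(C)=C([O-])C(C)[C@H]2[C@H](CO[Si](C)(C)C(C)(C)C)C1=O.[Li+] | intermediate
11 | cis-fused bicyclic enone: C10 ketone, C1=C2, ring-B C5=C6 TBS enol ether, CH2OTBS on C9 (C7 epimers) | CC1=C[C@H]2CC(C)=C(O[Si](C)(C)C(C)(C)C)C(C)[C@H]2[C@H](CO[Si](C)(C)C(C)(C)C)C1=O | intermediate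
12 | tertiary propargylic alcohol, OH and 1-propynyl on C10 (mixture at C10) | CC1=C[C@H]2CC(C)=C(O[Si](C)(C)C(C)(C)C)C(C)[C@H]2[C@H](CO[Si](C)(C)C(C)(C)C)C1(O)C#CC | intermediate
13 | (E)-dienone, C10=C11–C12(=O)CH3 with the acetyl group syn to C9 | CC1=C[C@H]2CC(C)=C(O[Si](C)(C)C(C)(C)C)C(C)[C@H]2[C@H](CO[Si](C)(C)C(C)(C)C)/C1=C\C(C)=O | intermediate
14 | (12R)-allylic alcohol | CC1=C[C@H]2CC(C)=C(O[Si](C)(C)C(C)(C)C)C(C)[C@H]2[C@H](CO[Si](C)(C)C(C)(C)C)/C1=C\[C@@H](C)O | intermediate
15 | (12R)-acetate | CC1=C[C@H]2CC(C)=C(O[Si](C)(C)C(C)(C)C)C(C)[C@H]2[C@H](CO[Si](C)(C)C(C)(C)C)/C1=C\[C@@H](C)OC(C)=O | intermediate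
16 | keto alcohol (C6 ketone, CH2OH on C9), unequilibrated mixture at C5 and C7 | CC1=C[C@H]2CC(C)C(=O)C(C)[C@H]2[C@H](CO)/C1=C\[C@@H](C)OC(C)=O | intermediate
17 | keto alcohol with both ring-B methyl groups equatorial (target configuration at C3, C5, C7, C8, C9, C12) | CC1=C[C@H]2C[C@H](C)C(=O)[C@H](C)[C@H]2[C@H](CO)/C1=C\[C@@H](C)OC(C)=O | intermediate
18 | keto aldehyde (CHO on C9) | CC1=C[C@H]2C[C@H](C)C(=O)[C@H](C)[C@H]2[C@H](C=O)/C1=C\[C@@H](C)OC(C)=O | intermediate
19 | (E)-enal, C9–CH=C(CH3)–CHO | CC1=C[C@H]2C[C@H](C)C(=O)[C@H](C)[C@H]2[C@H](/C=C(\C)C=O)/C1=C\[C@@H](C)OC(C)=O | intermediate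
20 | (E,E)-dienal, C9–CH=C(CH3)–CH=C(CH3)–CHO | CC1=C[C@H]2C[C@H](C)C(=O)[C@H](C)[C@H]2[C@H](/C=C(\C)/C=C(\C)C=O)/C1=C\[C@@H](C)OC(C)=O | intermediate
21 | (E,E)-dienol | CC1=C[C@H]2C[C@H](C)C(=O)[C@H](C)[C@H]2[C@H](/C=C(\C)/C=C(\C)CO)/C1=C\[C@@H](C)OC(C)=O | intermediate
22 | epoxy alcohol (C3′/C4′ oxirane, CH2OH on C4′) | CC1=C[C@H]2C[C@H](C)C(=O)[C@H](C)[C@H]2[C@H](/C=C(\C)[C@@H]2O[C@@]2(C)CO)/C1=C\[C@@H](C)OC(C)=O | intermediate
23 | epoxy aldehyde | CC1=C[C@H]2C[C@H](C)C(=O)[C@H](C)[C@H]2[C@H](/C=C(\C)[C@@H]2O[C@@]2(C)C=O)/C1=C\[C@@H](C)OC(C)=O | intermediate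
24 | methyl ester and C12 acetate of the target | CC1=C[C@H]2C[C@H](C)C(=O)[C@H](C)[C@H]2[C@H](/C=C(\C)[C@@H]2O[C@@]2(C)/C=C/C(=O)OC)/C1=C\[C@@H](C)OC(C)=O | intermediate
25 | CNP0414188.1 | CC1=C[C@H]2C[C@H](C)C(=O)[C@H](C)[C@H]2[C@H](/C=C(\C)[C@@H]2O[C@@]2(C)/C=C/C(=O)O)/C1=C\[C@@H](C)O | target

**Step count and risks**

Total step count: 18. Longest linear sequence: 18 steps, from (R)-(−)-carvone.

Steps most likely to fail:

1. Step 7 (proposed method). The doubly complexed substrate may fail to cyclise for steric reasons, deprotonation may leak to C9 so that the ring closes through the wrong carbon, or O-silylation of the hindered aluminium enolate may be incomplete. The fallback uses known chemistry and sets out from 8. The template is dropped in favour of thermodynamic enolate control: KOt-Bu (1.05 equiv) in THF/t-BuOH at −40 °C should equilibrate the enolates towards the linear potassium dienolate, the species behind the classical deconjugation and alkylation of 4-en-3-ones. That dienolate can close a six-membered ring only through C3, and trapping the resulting potassium enolate with TBSCl comes back to the route at 11. No new compound is made. This is not the first choice because equilibrating base invites β-elimination of the silyloxy group at C9 and epimerisation at C3.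

2. Step 9. The silyl enol ether may be lost to adventitious acid, the allylic hydroxyl may transpose towards C2 instead of rearranging, or the olefin geometry may be eroded. The fallback sets out from 11 and bypasses 12. Aldol addition of the lithium enolate of acetone (LiN(iPr)2, acetone, THF, −78 °C, with CeCl3 if enolisation of 11 competes) to the C10 ketone would give the β-hydroxy ketone F1. Dehydration with methyl N-(triethylammoniosulfonyl)carbamate (inner salt) by way of the acidic C11 hydrogens should give the conjugated (E)-dienone and comes back to the route at 13.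

3. Step 13. During the thermal olefination the β,γ-olefin (C10=C11) of aldehyde 18 may migrate into conjugation with the aldehyde, or C9 may epimerise. The fallback sets out from crude 18. The more nucleophilic acyl ylide Ph3P=C(CH3)C(O)SEt should react at room temperature in CH2Cl2 to give the S-ethyl enethioate F2. Fukuyama reduction (Et3SiH, Pd on carbon, that is zerovalent palladium metal, acetone, rt) would then convert the thioester into the aldehyde without touching the C6 ketone, and comes back to the route at 19.

Further compounds
F0 | step 7 | none | none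
F1 | step 9 | β-hydroxy ketone, OH and CH2C(=O)CH3 on C10 | CC1=C[C@H]2CC(C)=C(O[Si](C)(C)C(C)(C)C)C(C)[C@H]2[C@H](CO[Si](C)(C)C(C)(C)C)C1(O)CC(C)=O
F2 | step 13 | S-ethyl (E)-enethioate, C9–CH=C(CH3)–C(=O)SEt | CC1=C[C@H]2C[C@H](C)C(=O)[C@H](C)[C@H]2[C@H](/C=C(\C)C(=O)SCC)/C1=C\[C@@H](C)OC(C)=O
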